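**Strategy.** The route rests on disconnecting the ring bond between C4, the carbon bearing the exocyclic methylene, and C3, the carbon bearing the side chain (ring numbering: C1 carbinol, C2 gem-dimethyl). The key step is a 6-exo-dig radical cyclization of a C3 radical onto a terminal alkyne, run inside a temporary seven-membered lactone that ties the C1 oxygen to the first three side-chain carbons. In one operation it closes the cyclohexane, creates the methylidene group and sets C3, because the lactone bridge allows only the cis-1,3 arrangement of C1–O and the C3 chain across C2. The precursor is a monocyclic oxepanone xanthate with a butynyl arm; the lactone later becomes the chain alkyne.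

Key step: step 5

**Route**

Step 1
Reactants: 1 pent-4-ynal; 2 prenylmagnesium chloride
Product: 5 (4S)-3,3-dimethyloct-1-en-7-yn-4-ol, via prenylborane 3 (not isolated), via borinate ester 4 (not isolated)
Conditions: (+)-Ipc2BOMe, Et2O, 0 °C to rt (2 added first); then 1, −78 °C; then HOCH2CH2NH2, rt
Reagents that add atoms: none
Why: Brown allylboration with a prenyl(diisopinocampheyl)borane of the (−)-α-pinene series, which adds through a chair Zimmerman–Traxler transition state with its CMe2 terminus to the Re face of the aldehyde and so sets the (S)-carbinol (target C1) while building the quaternary C2 with its vinyl group; the terminal alkyne is inert to the borane.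

Step 2
Reactants: 6 bromoacetic acid; 7 potassium O-ethyl carbonodithioate
Product: 8 2-[(ethoxycarbonothioyl)sulfanyl]acetic acid
Conditions: acetone, 0 °C to rt
Reagents that add atoms: none
Why: SN2 S-alkylation of the xanthate salt by the α-bromo acid should give the carboxymethyl xanthate that serves as radical source.

Step 3
Reactants: 5 (4S)-3,3-dimethyloct-1-en-7-yn-4-ol; 8 2-[(ethoxycarbonothioyl)sulfanyl]acetic acid
Product: 9 (6S)-4-[(ethoxycarbonothioyl)sulfanyl]-6-hydroxy-5,5-dimethyldec-9-ynoic acid (both C4 epimers)
Conditions: dilauroyl peroxide (cat., in portions), ClCH2CH2Cl (1 M), reflux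
Reagents that add atoms: none
Why: Degenerative xanthate-transfer radical addition, in which the electrophilic carboxymethyl radical adds to the unhindered CH2 terminus of the vinyl group faster than to the alkyne and, at this concentration, the secondary adduct radical is capped by xanthate transfer before it can cyclize; the new xanthate-bearing centre (target C3) forms as a mixture of epimers, which does not matter because it becomes a radical in step 5.

Step 4
Reactants: 9 (6S)-4-[(ethoxycarbonothioyl)sulfanyl]-6-hydroxy-5,5-dimethyldec-9-ynoic acid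
Product: 10 O-ethyl S-[(7S)-7-(but-3-yn-1-yl)-6,6-dimethyl-2-oxooxepan-5-yl] carbonodithioate
Conditions: 2-methyl-6-nitrobenzoic anhydride, DMAP, Et3N, CH2Cl2 (2 mM, slow addition of 9), rt
Reagents that add atoms: none
Why: Shiina lactonization through the mixed anhydride, where acyl activation under non-alkoxide conditions lets the hindered hydroxyl close the seven-membered ring (helped by the gem-dimethyl group) without attack on the xanthate; this installs the temporary tether and touches no stereocentre.

Step 5
Reactants: 10 O-ethyl S-[(7S)-7-(but-3-yn-1-yl)-6,6-dimethyl-2-oxooxepan-5-yl] carbonodithioate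
Product: 11 (1S,6R)-10,10-dimethyl-7-methylidene-2-oxabicyclo[4.3.1]decan-3-one
Conditions: Bu3SnH (syringe pump), AIBN (cat.), benzene (5 mM), reflux
Reagents that add atoms: none
Why: The tributylstannyl radical adds to the thiocarbonyl sulfur and the S–C bond breaks to give a secondary radical at target C3 inside the oxepanone; this radical attacks the internal carbon of the terminal alkyne held on target C1, and the vinyl radical so formed takes a hydrogen atom from Bu3SnH to leave the exocyclic methylene on C4. The closest known reaction type is the tin-hydride radical cyclization of xanthates onto terminal alkynes (hept-6-ynyl radical closure). The cyclohexane closes in the 6-exo-dig mode, which turns the monocyclic lactone into a bridged 2-oxabicyclo[4.3.1]decanone. The new stereocentre C3 is controlled by the lactone tether: O1 and the first side-chain carbon are joined by a two-carbon bridge, so only the cis-1,3 bridged ring can form, and the (S)-carbinol therefore fixes C3 as (R) from either xanthate epimer. The step needs ring closure to outrun hydrogen transfer to the C3 radical and exo attack to beat 7-endo attack; the low stationary Bu3SnH concentration, the gem-dimethyl group next to the radical and the geometric preference for attack at the internal alkyne carbon should secure this.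

Step 6
Reactants: 11 (1S,6R)-10,10-dimethyl-7-methylidene-2-oxabicyclo[4.3.1]decan-3-one
Product: 13 (1S,3R)-3-(but-3-yn-1-yl)-2,2-dimethyl-4-methylidenecyclohexan-1-ol, via lactol 12 (not isolated)
Conditions: iBu2AlH, CH2Cl2, −78 °C; then MeOH, K2CO3, dimethyl (1-diazo-2-oxopropyl)phosphonate, −78 °C to rt
Reagents that add atoms: dimethyl (1-diazo-2-oxopropyl)phosphonate, COP(=O)(OC)C(=[N+]=[N-])C(C)=O
Why: Partial reduction of the lactone to the lactol followed in the same flask by Ohira–Bestmann homologation of the ring-opened hydroxy aldehyde should cleave the tether, free the C1 hydroxyl and turn the former lactone carbon into a terminal alkyne, with no stereocentre touched.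

Step 7
Reactants: 13 (1S,3R)-3-(but-3-yn-1-yl)-2,2-dimethyl-4-methylidenecyclohexan-1-ol
Product: 15 (1S,3R)-3-[(3E)-4-iodo-3-methylbut-3-en-1-yl]-2,2-dimethyl-4-methylidenecyclohexan-1-ol, via alkenylalane 14 (not isolated)
Conditions: Me3Al, Cp2ZrCl2 (cat.), CH2Cl2, 0 °C to rt; then I2, THF, −30 to 0 °C
Reagents that add atoms: trimethylaluminium, C[Al](C)C; iodine, II
Why: Negishi zirconium-catalyzed syn-methylalumination places methyl on the internal and aluminium on the terminal alkyne carbon, and iodinolysis with retention should give the (E)-trisubstituted vinyl iodide; the hydroxyl travels as its aluminium alkoxide and the 1,1-disubstituted ring alkene does not react.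

Step 8
Reactants: 16 (2E,6E)-farnesol
Product: 17 (2E,6E)-farnesal
Conditions: MnO2, CH2Cl2, rt
Reagents that add atoms: none
Why: Allylic oxidation on MnO2 stops at the enal and keeps both double-bond geometries.

Step 9
Reactants: 17 (2E,6E)-farnesal
Product: 18 (3E,7E)-4,8,12-trimethyltrideca-1,3,7,11-tetraene
Conditions: Ph3PCH3Br, KOtBu, THF, 0 °C to rt
Reagents that add atoms: methyltriphenylphosphonium bromide, C[P+](c1ccccc1)(c1ccccc1)c1ccccc1.[Br-]
Why: Wittig methylenation of the enal should give the terminal 1,3-diene without touching the trisubstituted (E)-alkenes.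

Step 10
Reactants: 18 (3E,7E)-4,8,12-trimethyltrideca-1,3,7,11-tetraene; 15 (1S,3R)-3-[(3E)-4-iodo-3-methylbut-3-en-1-yl]-2,2-dimethyl-4-methylidenecyclohexan-1-ol
Product: 20 achilleol A, via alkylborane 19 (not isolated)
Conditions: 18, 9-BBN, THF, 0 °C to rt; then 15, Pd(dppf)Cl2 (cat.), AsPh3, Cs2CO3, DMF/H2O, rt
Reagents that add atoms: none
Why: Chemoselective anti-Markovnikov hydroboration of the monosubstituted diene terminus gives a homoallylic B-alkyl borane, and B-alkyl Suzuki–Miyaura coupling with the vinyl iodide (oxidative addition to zerovalent palladium, transmetalation, reductive elimination, all with retention of alkene geometry) should join the halves to the (3E,7E,11E) chain; the free hydroxyl is tolerated and no stereocentre is formed.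

**Compound list**

1 | pent-4-ynal | C#CCCC=O | starting material
2 | prenylmagnesium chloride (3-methylbut-2-en-1-ylmagnesium chloride) | CC(C)=CC[Mg]Cl | starting material
3 | (3-methylbut-2-en-1-yl)bis(isopinocampheyl)borane, (−)-α-pinene series | CC(C)=CCB([C@H]1C[C@H]2C[C@@H]([C@@H]1C)C2(C)C)[C@H]1C[C@H]2C[C@@H]([C@@H]1C)C2(C)C | intermediate (not isolated)
4 | (4S)-3,3-dimethyloct-1-en-7-yn-4-yl bis(isopinocampheyl)borinate | C#CCC[C@H](OB([C@H]1C[C@H]2C[C@@H]([C@@H]1C)C2(C)C)[C@H]1C[C@H]2C[C@@H]([C@@H]1C)C2(C)C)C(C)(C)C=C | intermediate (not isolated)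
5 | (4S)-3,3-dimethyloct-1-en-7-yn-4-ol | C#CCC[C@H](O)C(C)(C)C=C | intermediate
6 | bromoacetic acid | OC(=O)CBr | starting material
7 | potassium O-ethyl carbonodithioate (potassium ethyl xanthate) | CCOC(=S)[S-].[K+] | starting material
8 | 2-[(ethoxycarbonothioyl)sulfanyl]acetic acid | CCOC(=S)SCC(=O)O | intermediate
9 | (6S)-4-[(ethoxycarbonothioyl)sulfanyl]-6-hydroxy-5,5-dimethyldec-9-ynoic acid (C4 epimers) | C#CCC[C@H](O)C(C)(C)C(SC(=S)OCC)CCC(=O)O | intermediate
10 | O-ethyl S-[(7S)-7-(but-3-yn-1-yl)-6,6-dimethyl-2-oxooxepan-5-yl] carbonodithioate (C5 epimers) | C#CCC[C@@H]1OC(=O)CCC(SC(=S)OCC)C1(C)C | intermediate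
11 | (1S,6R)-10,10-dimethyl-7-methylidene-2-oxabicyclo[4.3.1]decan-3-one (bridged lactone) | C=C1CC[C@H]2C(C)(C)[C@@H]1CCC(=O)O2 | intermediate
12 | (1S,6R)-10,10-dimethyl-7-methylidene-2-oxabicyclo[4.3.1]decan-3-ol (lactol, both anomers) | C=C1CC[C@H]2C(C)(C)[C@@H]1CCC(O)O2 | intermediate (not isolated)
13 | (1S,3R)-3-(but-3-yn-1-yl)-2,2-dimethyl-4-methylidenecyclohexan-1-ol | C=C1CC[C@H](O)C(C)(C)[C@@H]1CCC#C | intermediate
14 | (E)-alkenyl(dimethyl)alane of 13, carried as its dimethylaluminium alkoxide | C=C1CC[C@H](O[Al](C)C)C(C)(C)[C@@H]1CC/C(C)=C/[Al](C)C | intermediate (not isolated)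
15 | (1S,3R)-3-[(3E)-4-iodo-3-methylbut-3-en-1-yl]-2,2-dimethyl-4-methylidenecyclohexan-1-ol | C=C1CC[C@H](O)C(C)(C)[C@@H]1CC/C(C)=C/I | intermediate
16 | (2E,6E)-farnesol | OC/C=C(\C)CC/C=C(\C)CCC=C(C)C | starting material
17 | (2E,6E)-farnesal | O=C/C=C(\C)CC/C=C(\C)CCC=C(C)C | intermediate
18 | (3E,7E)-4,8,12-trimethyltrideca-1,3,7,11-tetraene | C=C/C=C(\C)CC/C=C(\C)CCC=C(C)C | intermediate
19 | 9-[(3E,7E)-4,8,12-trimethyltrideca-3,7,11-trien-1-yl]-9-borabicyclo[3.3.1]nonane | B1(CC/C=C(\C)CC/C=C(\C)CCC=C(C)C)C2CCCC1CCC2 | intermediate (not isolated)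
20 | achilleol A, (1S,3R)-2,2-dimethyl-4-methylidene-3-[(3E,7E,11E)-3,8,12,16-tetramethylheptadeca-3,7,11,15-tetraen-1-yl]cyclohexan-1-ol | C=C1CC[C@H](O)C(C)(C)[C@@H]1CC/C(C)=C/CC/C=C(\C)CC/C=C(\C)CCC=C(C)C | target

**Step count**

Total steps: 10. Longest linear sequence: 7 steps (1, 3, 4, 5, 6, 7, 10).

**Steps most likely to fail**

Step 5 (key ring closure). What may go wrong: hydrogen transfer to the C3 radical, from Bu3SnH or by a 1,5-shift from the propargylic CH2, outruns the 6-exo-dig closure, so that the xanthate is merely reduced. The fallback reverses the polarity of the ring closure and closes the lactone by metathesis. It sets out from 5. Esterification with but-3-enoic acid (DCC, DMAP, CH2Cl2) should give the ester (4S)-3,3-dimethyloct-1-en-7-yn-4-yl but-3-enoate F1. Bromoboration of the alkyne with B-bromo-9-BBN and protonolysis with AcOH should give the 2-bromoalkene (4S)-7-bromo-3,3-dimethylocta-1,7-dien-4-yl but-3-enoate F2. Ring-closing metathesis with the second-generation Grubbs catalyst, in which the vinyl bromide should not take part, should give the unsaturated lactone (7S)-7-(3-bromobut-3-en-1-yl)-6,6-dimethyl-6,7-dihydrooxepin-2(3H)-one F3. Bu3SnH and AIBN should then generate the vinyl radical at the bromine-bearing carbon, which adds in the 6-exo-trig mode to the ring alkene carbon next to the gem-dimethyl carbon. Hydrogen transfer brings the route back to 11 with the same tether-enforced cis geometry.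

Step 4 (lactonization). What may go wrong: acylation of the hindered secondary hydroxyl next to the quaternary carbon is slower than intermolecular ester formation, so that oligomers form instead of the seven-membered ring. The fallback replaces the ester tether by a silicon tether that is delivered intramolecularly. It sets out from 5. Silylation with (bromomethyl)chlorodimethylsilane (Et3N, DMAP, CH2Cl2) should give the silyl ether (4S)-4-{[(bromomethyl)dimethylsilyl]oxy}-3,3-dimethyloct-1-en-7-yne F4. Bu3SnH and AIBN under high dilution should trigger 7-endo attack of the α-silyl radical on the vinyl terminus, followed by the same 6-exo-dig closure, to give the bridged siloxane (1S,6R)-3,3,10,10-tetramethyl-7-methylidene-2-oxa-3-silabicyclo[4.3.1]decane F5. Tamao–Fleming oxidation (H2O2, KF, KHCO3, THF/MeOH) should give the diol (1S,3R)-3-(2-hydroxyethyl)-2,2-dimethyl-4-methylidenecyclohexan-1-ol F6. Selective iodination of the primary hydroxyl (I2, PPh3, imidazole) should give the iodide (1S,3R)-3-(2-iodoethyl)-2,2-dimethyl-4-methylidenecyclohexan-1-ol F7. Displacement with lithium acetylide–ethylenediamine complex in DMSO brings the route back to 13.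

Step 6 (lactone to alkyne). What may go wrong: over-reduction of the bridged lactone to the diol, or incomplete opening of the lactol to the hydroxy aldehyde, so that the homologation stalls. The fallback goes through a methyl ketone instead. It sets out from 11. Addition of MeLi (1 equiv, THF, −78 °C) should open the lactone to the hydroxy methyl ketone 4-[(1R,3S)-3-hydroxy-2,2-dimethyl-6-methylidenecyclohexyl]butan-2-one F8. Kinetic enolization with LDA, trapping with ClP(O)(OEt)2 and elimination of the enol phosphate with more LDA bring the route back to 13.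

**Further compounds**

F1 | step 5 | (4S)-3,3-dimethyloct-1-en-7-yn-4-yl but-3-enoate | C#CCC[C@H](OC(=O)CC=C)C(C)(C)C=C
F2 | step 5 | (4S)-7-bromo-3,3-dimethylocta-1,7-dien-4-yl but-3-enoate | C=C(Br)CC[C@H](OC(=O)CC=C)C(C)(C)C=C
F3 | step 5 | (7S)-7-(3-bromobut-3-en-1-yl)-6,6-dimethyl-6,7-dihydrooxepin-2(3H)-one | C=C(Br)CC[C@@H]1OC(=O)CC=CC1(C)C
F4 | step 4 | (4S)-4-{[(bromomethyl)dimethylsilyl]oxy}-3,3-dimethyloct-1-en-7-yne | C#CCC[C@H](O[Si](C)(C)CBr)C(C)(C)C=C
F5 | step 4 | (1S,6R)-3,3,10,10-tetramethyl-7-methylidene-2-oxa-3-silabicyclo[4.3.1]decane | C=C1CC[C@H]2C(C)(C)[C@@H]1CC[Si](C)(C)O2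
F6 | step 4 | (1S,3R)-3-(2-hydroxyethyl)-2,2-dimethyl-4-methylidenecyclohexan-1-ol | C=C1CC[C@H](O)C(C)(C)[C@@H]1CCO
F7 | step 4 | (1S,3R)-3-(2-iodoethyl)-2,2-dimethyl-4-methylidenecyclohexan-1-ol | C=C1CC[C@H](O)C(C)(C)[C@@H]1CCI
F8 | step 6 | 4-[(1R,3S)-3-hydroxy-2,2-dimethyl-6-methylidenecyclohexyl]butan-2-one | C=C1CC[C@H](O)C(C)(C)[C@@H]1CCC(C)=O
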